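The constants worth having from these runs are not rate constants but crossing points, each read from one run with its own temperature, initiator and solid monomer.

| flask | solid monomer | initiator | temperature | remark | time |
|---|---|---|---|---|---|
| beta | 34 mM | 0.57 mM | 55 °C | run made earlier |  |
| zeta | 34 mM | 1.3 mM | 90 °C | run made earlier |  |
| epsilon | 68 mM | 0.85 mM | 55 °C | run made earlier |  |
| midnight | 34 mM | 0.85 mM |  | at 60 °C until 3.0 h, from then on at 120 °C | 15 h |
| dawn | 34 mM | 0.85 mM | 120 °C |  | 15 h |
| autumn | 34 mM | 0.85 mM | 60 °C |  | 15 h |
| winter | 34 mM | 0.85 mM | 90 °C |  | 15 h |

- beta (time / h: monomer in chains / %, uncatalysed product / %, solid monomer / %): 60.0: 93.1, 8.3, 0; 120: 91.8, 8.1, 0; 144: 92.2, 8.0, 0.8; 240: 93.0, 7.3, 0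
- zeta (time / h: monomer in chains / %, uncatalysed product / %, solid monomer / %): 12.0: 85.2, 15.6, 0.4; 20.0: 85.5, 14.4, 0; 25.0: 86.8, 14.2, 0.3; 40.0: 85.9, 14.9, 0.3
- epsilon (time / h: monomer in chains / %, uncatalysed product / %, solid monomer / %): 60.0: 95.5, 4.6, 0.1; 120: 95.4, 4.3, 0.9; 144: 95.6, 4.5, 0; 240: 94.3, 3.8, 0.2

(readings scatter by 0.5 percentage points)

- solid monomer is a solid; its amount is given per volume of the solution
- at the start none of the solid monomer is in solution

1. the best flask by share of monomer in chains in all that became monomer in chains or uncatalysed product; "all alike" if 1.5 percentage points covers them all (midnight / dawn / autumn / winter / all alike)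
2. share of monomer in chains in all that became monomer in chains or uncatalysed product, midnight
3. share of monomer in chains in all that became monomer in chains or uncatalysed product, dawn
4. share of monomer in chains in all that became monomer in chains or uncatalysed product, autumn
5. share of monomer in chains in all that became monomer in chains or uncatalysed product, winter

Beta, zeta and epsilon read level from their first reading, so each gives one split of the charge between monomer in chains and uncatalysed product. With its readings averaged, zeta gives 0.224 mM and beta 0.0488 mM. This is the crossing initiator: initiator charge times product fraction over chain fraction, the charge at which the two fractions would be equal if the crossing stayed put as the initiator moved.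

My view is a divider with a corner: the chain share, the selectivity, is initiator over initiator plus crossing. Epsilon, with twice the solid monomer, reads 0.0384 mM, lower than beta, so I compare only beta and zeta, which share a charge. Between them the temperature goes from 55 °C to 90 °C and the initiator from 0.57 mM to 1.3 mM; the crossing grows 4.59-fold, and I put that on temperature as my own assumption and run it straight in reciprocal temperature. That gives 0.0619 mM for autumn and 0.665 mM for dawn. The shares are then 93.2% for autumn, 79.2% for winter and 56.1% for dawn. No reading tells how far midnight gets before its change, so I take the midpoint of autumn and dawn, 74.7%.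

The forecast holds a steeper view: product over chains falls as initiator to the power 1.6, read from beta against epsilon, and “charge matters little”. It names autumn best, with 94% there, 77% for winter, 45% for dawn and 52% for midnight. We part hardest at midnight, where my share stands higher by 23 percentage points, against 11 points at dawn.

The simulation gives autumn best, at 92.6%, with winter 82.1%, midnight 77.1% and dawn 64.9%. Dawn lies above my share by 8.8 points and above the forecast's by 20 points. The forecast's view keeps the cool end: at autumn it stands 1.4 points from the flask.

    solid monomer ⇌ free monomer, rate k1*(cs1 - [free monomer]) while solid is left; crystals form when [free monomer] > cs1 (solubility = 11.0 mM, k = 4.46 × 10⁻⁴ s⁻¹)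
    free monomer → uncatalysed product (k = 1.89 × 10⁻⁵ s⁻¹, Ea = 100 kJ mol⁻¹)
    free monomer + initiator → living end + monomer in chains (k = 0.00292 M⁻¹ s⁻¹, Ea = 78.0 kJ mol⁻¹)
    free monomer + living end → monomer in chains + living end, rate k4*[living end]*[free monomer] (k = 1.59 M⁻¹ s⁻¹, Ea = 60.0 kJ mol⁻¹)
    (constants at 60 °C)

Read back from its final fractions, winter has a crossing of 0.185 mM, lower than the 0.224 mM read from zeta. Midnight's final fractions give 0.252 mM. The neighbour of midnight, charged with 1.4 mM of initiator, then reckons at 84.7% in chains. That neighbour flask gives 84.2%.

(The runs stem from a simulated flask for an exercise; the scatter is artificial.)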